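## Structural features

- The target is a biflavonoid. A 5,7,4'-trihydroxyflavanone (rings A, C, B) is bonded through C3 of ring C to C8'' of a 5'',4'''-dihydroxyflavone, and O7'' of that flavone carries a sulfate monoester.
- C2 and C3 of ring C are neighbouring stereocentres with the (2R,3S) configuration. The C2 aryl group and the C3 flavonyl group are trans (both equatorial).
- C3 is alpha to the C4 ketone and epimerises through the enol, trans being the stable arrangement. C2 is a benzylic aryl-ether carbon that is lost only if ring C opens by beta-elimination of the ring-A phenoxide under base.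
- The aryl sulfate is acid-labile, the flavanone is base-labile and the five free phenols are oxidisable, so the sulfate must come late and the last deprotection must be neutral.
- The C3–C8'' bond joins a tertiary carbon to an arene carbon flanked by O7'' and by C8a''–O1''. It is the most crowded bond, and rotation about it is expected to be slow.
- The real difficulties are this crowded bond, the distinction of O7'' from five other phenolic oxygens, and absolute control at C2 next to an epimerisable C3.
- The key step uses the substitution pattern of ring A: the acyl carbon C4 sits on C4a, O1 on the adjacent C8a, and an ether oxygen on C5 beside C4a. A 3-alkoxyaryne produces exactly this pattern when it takes up a carboxylate and the acyl group shifts from oxygen to carbon. If the acid already holds C3 with its flavonyl group and C2 as an enol-ether carbon, ring C closes in the same operation.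

## Logic of the disconnections

**25 back to 21.** The S–O7'' bond and the five benzylic C–O bonds are cut. The sulfate is fragile, so it goes on last but one, onto the only free phenol of 22, and the benzyl groups come off by neutral hydrogenolysis from the salt 23. This reduces the problem to a fully protected biflavonoid 21 in which O7'' alone carries an acid-labile acetal. The forward steps must unmask O7'' without touching benzyl ethers, sulfate it despite the ortho substituent, and debenzylate without acid, base or over-reduction.

**21 back to 18 and 19.** The C2–aryl bond is cut. This removes both stereocentres at once and leaves a flat, achiral 3-arylchromone 18 and a simple aryl donor 19. The forward step must add the aryl group to one face of C2 of a chromone that carries a bulky C3 substituent. C3 is then left to settle trans by enolisation, so only one centre needs catalyst control.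

**18 back to 15 and 7 (key step).** O1–C8a, C4–C4a and O1–C2 are cut, and ring C disappears. The ring-A carbons C8a and C4a become the two ends of the aryne 16 released from 7. C4 becomes the carboxyl carbon of 15, C3 its alpha carbon (already bonded to C8''), and C2 its methoxy-bearing beta carbon. The gain is large: the crowded C3–C8'' bond is reduced to an aryl–CH2 bond made much earlier, and the two halves are joined late. The forward step needs regioselective capture of the carboxylate by the aryne, acyl transfer to carbon through 17, and addition–elimination closure.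

**15 back to 12.** The bond between the alpha carbon and the future C2, and the O–CH3 bond of the enol ether, are cut. This leaves an arylacetic ester 12 with an ordinary acidic methylene. The forward steps are a formylation through 13 to 14, which must be O-methylated and not C-methylated, and an ester cleavage to 15 that spares the enol ether.

**12 back to 8.** The C8''–CH2 bond is cut to the iodide 11, the C8''–I bond to 10, and the three O-protecting bonds to 9 and then 8. This reaches a commercial flavone that already has every ring atom of the lower unit. The forward steps need selective acetal formation at O7'' before benzylation, iodination at C8'' and not C6'', and a cross-coupling at a doubly ortho-substituted iodide.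

**7 back to 1.** The O–S bond of the triflate and the C–Si bond are cut, through 6, 5 and 2. The symmetric phenol 1 has two equivalent positions between the phenolic oxygen and a benzyloxy group, so directed metalation can give only one silyl regioisomer. The forward steps need ortho-lithiation that is faster than benzylic deprotonation.

## Other disconnections considered

**Alternative 1:** The pyranone of the flavone unit is cut at C4a''–C4'', C4''–C3'' and O1''–C2''.

- Forward step: the iodoresorcinol A2, carbon monoxide A4 and 4-(benzyloxy)phenylacetylene A3 would be joined under palladium catalysis. A carbonylative alkynylation gives an ortho-hydroxyaryl ynone, which closes 6-endo to give A1.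
- In favour: A1 is identical with 22, so the endgame is the same. The free 7''-hydroxyl appears without any protecting group, which is better than the chosen plan on protecting-group economy. The resorcinol before iodination has two equivalent open positions, so mono-iodination is unambiguous. The carbonylative annulation of ortho-iodophenols with alkynes is an established reaction type, whereas the chosen key step is an extension. On precedent for the key step itself the alternative is the better one.
- Against: A2 must already hold both stereocentres and the crowded C3–aryl bond, so the two hardest problems are only moved earlier, onto a phloroglucinol-type aryl group that is even harder to introduce.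
- Against: A2 has a free phenol on the aryl group alpha to the C4 ketone, and such compounds tend to cyclodehydrate to benzofurans.
- Against: amine base, heat and carbon monoxide A4 act on a base-sensitive flavanone. A 5-exo closure to an aurone competes with the 6-endo closure. A toxic gas under pressure is a safety cost.
- Comparison: both key steps form three bonds and one ring, and the step counts are similar. The chosen plan is better in keeping ring C flat and achiral until the end and in avoiding carbon monoxide.

**Alternative 2:** Ring C is cut at O1–C2 and C3–C4.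

- Forward step: the salicylaldehyde A6 and trimethyl orthoformate A7 would give a 4-methoxy ortho-quinone methide under acid. This would add to the E-stilbene A8 in the presence of a chiral phosphoric acid to give the all-trans chroman A5.
- In favour: both stereocentres and two ring bonds form in one step. The trans relationship comes directly from the alkene geometry and does not rely on epimerisation, which is better than the chosen plan on stereochemical directness. The sulfate is already present as its trichloroethyl diester.
- Against: A8 is a poor partner for an inverse-demand cycloaddition. Its flavonyl end is hindered and electron-poor, so reactivity and regiochemistry rest on the 4-benzyloxyphenyl end alone. An internal stilbene also offers the catalyst no hydrogen-bonding handle.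
- Against: A5 is at the wrong oxidation level at C4. Hydrolysis and oxidation next to an epimerisable centre are needed, with the sulfate diester present.
- Comparison: about three steps follow the key step, against four in the chosen plan, so step economy is equal or slightly better. The mechanistic risk in the key step is judged higher.

**Alternative 3:** Ring C is cut at C3–C4.

- Forward step: a chiral triazolylidene would convert the aldehyde of the keto-aldehyde A10 into an acyl-anion equivalent that attacks the flavonyl ketone. The alpha-aryloxy centre racemises under the base, so one enantiomer is drawn through to A9.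
- In favour: the enantioselective intramolecular aldehyde–ketone benzoin closure to 3-hydroxychroman-4-ones is well studied. On precedent for the reaction class it equals or betters the conjugate addition used after the chosen key step. It also turns the labile C2 centre to advantage.
- Against: the acceptor is an aryl ketone on a doubly ortho-substituted ring, the least reactive kind.
- Against: the C3 hydroxyl is surplus and must be removed reductively. C3 is then set by thermodynamic protonation, exactly as in the chosen plan, so the point is equal. The intermediate enolate has the ring oxygen in the beta position and may open ring C.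
- Against: A10 needs several extra steps (a flavonyl benzyl ketone, alpha-functionalisation, phenol alkylation).
- Comparison: step economy is worse by at least two steps, and the oxidation level has to be corrected after the key step.

Key step: step 10

## Remarks before the steps

- Assumption: the target is drawn as the free aryl hydrogen sulfate. It is carried as the sodium salt and protonated with one equivalent of acid in the cold only at the very end.
- Structure check: 7 has silicon between the triflate and a benzyloxy group, so the aryne has the ether beside the triple bond. 15 is the E isomer (methoxy trans to carboxyl). Both are consistent, atom for atom, with 18, and no correction is needed.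
- Precursor design:
  - The acetal on O7'' is kept, but its chloromethyl ether reagent is generated and used in solution.
  - The enol ether is made with sodium methoxide and methyl tosylate, avoiding sodium hydride and dimethyl sulfate.
  - In the key step, 15 is held as its cesium carboxylate by excess CsF to limit proton return.
  - The aryne step is run in a pressure-rated vessel.
- Abbreviation in names: Fv = 5-(benzyloxy)-2-[4-(benzyloxy)phenyl]-7-(methoxymethoxy)-4-oxo-4H-chromen-8-yl.

## Route

Step 1
Reactants: 1 3,5-bis(benzyloxy)phenol
Product: 2 3,5-bis(benzyloxy)phenyl N-isopropylcarbamate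
Conditions: i-PrNCO (1.2 equiv), Et3N (0.2 equiv), CH2Cl2, rt
Reagents that add atoms: isopropyl isocyanate, CC(C)N=C=O
Why: Base-catalysed addition of the phenol to the isocyanate (carbamoylation) installs a group that directs ortho-metalation and can later be removed under mild base.

Step 2
Reactants: 2 3,5-bis(benzyloxy)phenyl N-isopropylcarbamate
Product: 5 3,5-bis(benzyloxy)-2-(trimethylsilyl)phenyl N-isopropylcarbamate, via N-silyl carbamate 3 (not isolated), via doubly silylated carbamate 4 (not isolated)
Conditions: TMSOTf (1.1 equiv), TMEDA (1.1 equiv), Et2O, rt; n-BuLi (2.2 equiv), TMEDA (2.2 equiv), −78 °C; TMSCl (3 equiv), −78 °C → rt; aq. NaHSO4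
Reagents that add atoms: chlorotrimethylsilane, C[Si](C)(C)Cl
Why: Directed ortho-metalation: after N-silylation in the flask the carbamate directs lithiation to the position it shares with a benzyloxy group (the two such positions are equivalent), and the aryllithium is quenched by the silyl chloride. The doubly activated ring position should be lithiated faster than a benzylic CH2 at −78 °C, and the N–Si bond is hydrolysed on work-up.

Step 3
Reactants: 5 3,5-bis(benzyloxy)-2-(trimethylsilyl)phenyl N-isopropylcarbamate
Product: 7 3,5-bis(benzyloxy)-2-(trimethylsilyl)phenyl trifluoromethanesulfonate, via silylphenol 6 (not isolated)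
Conditions: DBU (1.5 equiv), Et2NH (1.25 equiv), MeCN, 40 °C; then PhNTf2 (1.5 equiv), rt
Reagents that add atoms: N-phenylbis(trifluoromethanesulfonimide), O=S(=O)(N(c1ccccc1)S(=O)(=O)C(F)(F)F)C(F)(F)F
Why: E1cB cleavage of the N–H carbamate frees the phenoxide (the isocyanate released is trapped by diethylamine as a urea), and the phenoxide is triflated in the same flask by the mild triflimide, which leaves the C–Si bond alone.

Step 4
Reactants: 8 apigenin
Product: 9 5-hydroxy-2-(4-hydroxyphenyl)-7-(methoxymethoxy)-4H-chromen-4-one
Conditions: MOMCl (1.05 equiv, prepared in toluene from CH2(OMe)2, AcCl and ZnBr2 (0.01 mol %) and used as this solution), K2CO3 (1.0 equiv), DMF, 0 °C → rt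
Reagents that add atoms: chloromethyl methyl ether, COCCl
Why: Williamson-type O-alkylation of the most acidic phenol: O7–H is para to the pyranone carbonyl, O5–H is held in a hydrogen bond to that carbonyl and O4'–H is less acidic, so one equivalent of base and reagent should react at O7 first.

Step 5
Reactants: 9 5-hydroxy-2-(4-hydroxyphenyl)-7-(methoxymethoxy)-4H-chromen-4-one
Product: 10 5-(benzyloxy)-2-[4-(benzyloxy)phenyl]-7-(methoxymethoxy)-4H-chromen-4-one
Conditions: BnBr (2.6 equiv), K2CO3 (3 equiv), n-Bu4NI (cat.), DMF, 70 °C
Reagents that add atoms: benzyl bromide, BrCc1ccccc1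
Why: Williamson ether synthesis on both remaining phenols; the chelated 5-hydroxyl needs heating in DMF, and the acetal is stable to carbonate.

Step 6
Reactants: 10 5-(benzyloxy)-2-[4-(benzyloxy)phenyl]-7-(methoxymethoxy)-4H-chromen-4-one
Product: 11 5-(benzyloxy)-2-[4-(benzyloxy)phenyl]-8-iodo-7-(methoxymethoxy)-4H-chromen-4-one
Conditions: I2 (1.1 equiv), AgOCOCF3 (1.1 equiv), NaHCO3 (3 equiv), CH2Cl2, 0 °C → rt, dark
Reagents that add atoms: iodine, II
Why: Electrophilic aromatic iodination by trifluoroacetyl hypoiodite formed in the flask. With both ring oxygens alkylated, C8 (between one ether and the ring oxygen) is less hindered than C6 (between two bulky ethers), and bicarbonate removes the acid so that the acetal survives.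

Step 7
Reactants: 11 5-(benzyloxy)-2-[4-(benzyloxy)phenyl]-8-iodo-7-(methoxymethoxy)-4H-chromen-4-one
Product: 12 methyl 2-(Fv)acetate
Conditions: BrZnCH2CO2Me (2 equiv, from BrCH2CO2Me and TMSCl-activated Zn dust in THF), Pd(dba)2 (5 mol %), XPhos (10 mol %), THF, 60 °C
Reagents that add atoms: (2-methoxy-2-oxoethyl)zinc bromide, COC(=O)C[Zn]Br
Why: Negishi-type coupling of a Reformatsky reagent: zerovalent palladium inserts into the C–I bond, the zinc ester enolate transmetalates and reductive elimination gives the arylacetate. A bulky biaryl phosphine is chosen for the doubly ortho-substituted iodide, and the zinc enolate is too mild to attack the pyranone.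

Step 8
Reactants: 12 methyl 2-(Fv)acetate
Product: 14 methyl (E)-3-methoxy-2-(Fv)acrylate, via sodium formyl enolate 13 (not isolated)
Conditions: NaOMe (3 equiv), HCO2Me (10 equiv), THF, 0 °C → rt; evaporate; MeOTs (2 equiv), DMF, rt
Reagents that add atoms: methyl formate, COC=O; methyl p-toluenesulfonate, COS(=O)(=O)c1ccc(C)cc1
Why: Crossed Claisen condensation with the formate gives the formyl enolate, which a hard methylating agent alkylates on oxygen to give mainly the E enol ether, the standard entry to beta-methoxyacrylates. The alkene geometry is not critical because it disappears in step 10.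

Step 9
Reactants: 14 methyl (E)-3-methoxy-2-(Fv)acrylate
Product: 15 (E)-3-methoxy-2-(Fv)acrylic acid
Conditions: LiOH·H2O (3 equiv), THF/MeOH/H2O, rt → 40 °C; then 1 M HCl to pH 4, 0 °C
Reagents that add atoms: lithium hydroxide, [Li+].[OH-]
Why: Saponification at the acyl carbon, as known for beta-methoxyacrylate esters; brief cold acidification to pH 4 keeps the enol ether and the acetal intact.

Step 10
Reactants: 15 (E)-3-methoxy-2-(Fv)acrylic acid; 7 3,5-bis(benzyloxy)-2-(trimethylsilyl)phenyl trifluoromethanesulfonate
Product: 18 5,7-bis(benzyloxy)-3-(Fv)-4H-chromen-4-one, via aryne 16 (not isolated), via ortho-acyl phenoxide 17 (not isolated)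
Conditions: 7 (2 equiv), CsF (5 equiv, dried), THF, 125 °C, pressure-rated vessel
Reagents that add atoms: none
Why: Proposed new method: fluoride removes the silyl group of 7 and triflate leaves, giving aryne 16; the cesium carboxylate of 15 adds through oxygen to the aryne carbon remote from the flanking benzyloxy group (the future C8a), because that inductively withdrawing ether polarises the distorted triple bond and stabilises the aryl anion left on the adjacent carbon (the future C4a). The anion, held close to the ester carbonyl, attacks it through a four-membered tetrahedral intermediate that opens to the ortho-acyl phenoxide 17 (anionic oxygen-to-carbon acyl shift, forming C4–C4a). The phenoxide then adds 6-endo-trig to the beta carbon of the beta-methoxy enone and methoxide leaves from the enolate (addition–elimination, forming O1–C2), which closes ring C as the 4-pyranone. The closest known reactions are the fluoride-induced insertion of arynes into the C–O bond of carboxylic acids to give ortho-hydroxyaryl ketones and its tandem versions with acrylic acids (chroman-4-ones by oxa-Michael closure) and arylpropiolic acids (flavones); a beta-alkoxyacrylic acid with an addition–elimination closure is the untested part. No stereocentre is formed and the enol ether geometry is lost. The selectivities needed are the regiochemistry of carboxylate capture, secured by the benzyloxy group beside the aryne bond, and acyl transfer in preference to conjugate attack of the aryl anion on the beta carbon (which would give a coumarin), secured by the short carbanion–carbonyl distance in the preferred ester conformation and by the donor-deactivated beta carbon. Excess 7 makes up for aryne consumed by the liberated methoxide, and excess CsF keeps the acid as its carboxylate so that proton return to the aryl anion (plain O-arylation) is limited.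

Step 11
Reactants: 18 5,7-bis(benzyloxy)-3-(Fv)-4H-chromen-4-one; 19 4-(benzyloxy)phenylboronic acid
Product: 21 (2R,3S)-5,7-bis(benzyloxy)-2-[4-(benzyloxy)phenyl]-3-(Fv)chroman-4-one, via cis C3-epimer 20 (not isolated)
Conditions: 19 (2 equiv), Pd(OCOCF3)2 (10 mol %), (S)-4-tert-butyl-2-(pyridin-2-yl)-4,5-dihydrooxazole (12 mol %), NH4PF6 (30 mol %), H2O (5 equiv), ClCH2CH2Cl, 60 °C, held until C3 has equilibrated
Reagents that add atoms: none
Why: Proposed new method: the aryl group of 19 transmetalates to the cationic divalent palladium–pyridine-oxazoline complex, the C2=C3 bond of the 2-unsubstituted chromone inserts with face selection (aryl to C2, palladium to C3), and the oxygen-bound enolate is protonated by water; the closest known reaction is this same catalytic asymmetric conjugate addition of arylboronic acids to chromones without a C3 substituent, and a 3-arylchromone acceptor is untested. C2 is set by the ligand, whose tert-butyl group blocks one quadrant so that the aryl group goes to the face giving 2R (the S ligand is chosen by analogy with simple chromones, and its enantiomer is equally available if the C3 substituent reverses the sense), while C3 is set under thermodynamic control, since enolisation in the weakly acidic medium converts the kinetically protonated cis epimer 20 into the trans, diequatorial 21. The 2-aryl pyranone of the flavone unit is disubstituted at its beta carbon and more hindered, so it should not compete, and partial loss of the acetal would only deliver 22 early.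

Step 12
Reactants: 21 (2R,3S)-5,7-bis(benzyloxy)-2-[4-(benzyloxy)phenyl]-3-(Fv)chroman-4-one
Product: 22 (2R,3S)-5,7-bis(benzyloxy)-2-[4-(benzyloxy)phenyl]-3-{5-(benzyloxy)-2-[4-(benzyloxy)phenyl]-7-hydroxy-4-oxo-4H-chromen-8-yl}chroman-4-one
Conditions: HCl (1.25 M in MeOH, 5 equiv), CH2Cl2/MeOH, 0 °C → rt
Reagents that add atoms: none
Why: Acid-catalysed acetal exchange with methanol removes the methoxymethyl group while benzyl ethers and the flavanone tolerate dilute methanolic acid. Any remaining cis epimer equilibrates to trans through the enol under the same conditions.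

Step 13
Reactants: 22 (2R,3S)-5,7-bis(benzyloxy)-2-[4-(benzyloxy)phenyl]-3-{5-(benzyloxy)-2-[4-(benzyloxy)phenyl]-7-hydroxy-4-oxo-4H-chromen-8-yl}chroman-4-one
Product: 23 sodium 5-(benzyloxy)-2-[4-(benzyloxy)phenyl]-8-{(2R,3S)-5,7-bis(benzyloxy)-2-[4-(benzyloxy)phenyl]-4-oxochroman-3-yl}-4-oxo-4H-chromen-7-yl sulfate
Conditions: SO3·pyridine (5 equiv), pyridine, rt → 40 °C; then aq. NaHCO3
Reagents that add atoms: sulfur trioxide–pyridine complex, [O-]S(=O)(=O)[n+]1ccccc1; sodium hydrogencarbonate, [Na+].OC([O-])=O
Why: O-Sulfonation of the only free phenol by the sulfur trioxide–amine complex; the 7''-hydroxyl is acidic (para to the flavone carbonyl) and should react despite its ortho substituent. Pyridine is too weak a base to open the flavanone, and bicarbonate work-up gives the sodium salt.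

Step 14
Reactants: 23 sodium 5-(benzyloxy)-2-[4-(benzyloxy)phenyl]-8-{(2R,3S)-5,7-bis(benzyloxy)-2-[4-(benzyloxy)phenyl]-4-oxochroman-3-yl}-4-oxo-4H-chromen-7-yl sulfate
Product: 25 8-[(2R,3S)-5,7-dihydroxy-2-(4-hydroxyphenyl)-4-oxochroman-3-yl]-5-hydroxy-2-(4-hydroxyphenyl)-4-oxo-4H-chromen-7-yl hydrogen sulfate (CNP0271389.1), via sodium salt of the target 24 (not isolated)
Conditions: H2 (1 atm), 10% Pd/C, THF/MeOH, rt; filter; then HCl (1.0 equiv, 0.1 M in MeOH), 0 °C
Reagents that add atoms: none
Why: Hydrogenolysis of the five benzyl ethers over palladium under neutral conditions, which aryl sulfate salts survive. One atmosphere at room temperature should spare the flavone double bond and the benzylic C2–O1 bond, and one equivalent of cold acid then gives the hydrogen sulfate form.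

## Compound list

1 | 3,5-bis(benzyloxy)phenol | Oc1cc(OCc2ccccc2)cc(OCc2ccccc2)c1 | starting material
2 | 3,5-bis(benzyloxy)phenyl N-isopropylcarbamate | CC(C)NC(=O)Oc1cc(OCc2ccccc2)cc(OCc2ccccc2)c1 | intermediate
3 | 3,5-bis(benzyloxy)phenyl N-isopropyl-N-(trimethylsilyl)carbamate | CC(C)N([Si](C)(C)C)C(=O)Oc1cc(OCc2ccccc2)cc(OCc2ccccc2)c1 | intermediate (not isolated)
4 | 3,5-bis(benzyloxy)-2-(trimethylsilyl)phenyl N-isopropyl-N-(trimethylsilyl)carbamate | CC(C)N([Si](C)(C)C)C(=O)Oc1cc(OCc2ccccc2)cc(OCc2ccccc2)c1[Si](C)(C)C | intermediate (not isolated)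
5 | 3,5-bis(benzyloxy)-2-(trimethylsilyl)phenyl N-isopropylcarbamate | CC(C)NC(=O)Oc1cc(OCc2ccccc2)cc(OCc2ccccc2)c1[Si](C)(C)C | intermediate
6 | 3,5-bis(benzyloxy)-2-(trimethylsilyl)phenol | Oc1cc(OCc2ccccc2)cc(OCc2ccccc2)c1[Si](C)(C)C | intermediate (not isolated)
7 | 3,5-bis(benzyloxy)-2-(trimethylsilyl)phenyl trifluoromethanesulfonate | C[Si](C)(C)c1c(OCc2ccccc2)cc(OCc2ccccc2)cc1OS(=O)(=O)C(F)(F)F | intermediate
8 | apigenin | O=c1cc(-c2ccc(O)cc2)oc2cc(O)cc(O)c12 | starting material
9 | 5-hydroxy-2-(4-hydroxyphenyl)-7-(methoxymethoxy)-4H-chromen-4-one | O=c1cc(-c2ccc(O)cc2)oc2cc(OCOC)cc(O)c12 | intermediate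
10 | 5-(benzyloxy)-2-[4-(benzyloxy)phenyl]-7-(methoxymethoxy)-4H-chromen-4-one | O=c1cc(-c2ccc(OCc3ccccc3)cc2)oc2cc(OCOC)cc(OCc3ccccc3)c12 | intermediate
11 | 5-(benzyloxy)-2-[4-(benzyloxy)phenyl]-8-iodo-7-(methoxymethoxy)-4H-chromen-4-one | O=c1cc(-c2ccc(OCc3ccccc3)cc2)oc2c(I)c(OCOC)cc(OCc3ccccc3)c12 | intermediate
12 | methyl 2-(Fv)acetate | COC(=O)Cc1c(OCOC)cc(OCc2ccccc2)c2c(=O)cc(-c3ccc(OCc4ccccc4)cc3)oc12 | intermediate
13 | sodium enolate of methyl 3-oxo-2-(Fv)propanoate (enolate geometry not fixed) | [Na+].[O-]C=C(C(=O)OC)c1c(OCOC)cc(OCc2ccccc2)c2c(=O)cc(-c3ccc(OCc4ccccc4)cc3)oc12 | intermediate (not isolated)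
14 | methyl (E)-3-methoxy-2-(Fv)acrylate | CO/C=C(\c1c(OCOC)cc(OCc2ccccc2)c2c(=O)cc(-c3ccc(OCc4ccccc4)cc3)oc12)C(=O)OC | intermediate
15 | (E)-3-methoxy-2-(Fv)acrylic acid | CO/C=C(\c1c(OCOC)cc(OCc2ccccc2)c2c(=O)cc(-c3ccc(OCc4ccccc4)cc3)oc12)C(=O)O | intermediate
16 | 3,5-bis(benzyloxy)benzyne | C1#CC(OCc2ccccc2)=CC(OCc2ccccc2)=C1 | intermediate (not isolated)
17 | cesium 3,5-bis(benzyloxy)-2-[(E)-3-methoxy-2-(Fv)acryloyl]phenolate | CO/C=C(\c1c(OCOC)cc(OCc2ccccc2)c2c(=O)cc(-c3ccc(OCc4ccccc4)cc3)oc12)C(=O)c1c([O-])cc(OCc2ccccc2)cc1OCc1ccccc1.[Cs+] | intermediate (not isolated)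
18 | 5,7-bis(benzyloxy)-3-(Fv)-4H-chromen-4-one | O=c1c(-c2c(OCOC)cc(OCc3ccccc3)c3c(=O)cc(-c4ccc(OCc5ccccc5)cc4)oc23)coc2cc(OCc3ccccc3)cc(OCc3ccccc3)c12 | intermediate
19 | 4-(benzyloxy)phenylboronic acid | OB(O)c1ccc(OCc2ccccc2)cc1 | starting material
20 | (2R,3R)-5,7-bis(benzyloxy)-2-[4-(benzyloxy)phenyl]-3-(Fv)chroman-4-one (cis) | O=C1c2c(OCc3ccccc3)cc(OCc3ccccc3)cc2O[C@@H](c2ccc(OCc3ccccc3)cc2)[C@H]1c1c(OCOC)cc(OCc2ccccc2)c2c(=O)cc(-c3ccc(OCc4ccccc4)cc3)oc12 | intermediate (not isolated)
21 | (2R,3S)-5,7-bis(benzyloxy)-2-[4-(benzyloxy)phenyl]-3-(Fv)chroman-4-one (trans) | O=C1c2c(OCc3ccccc3)cc(OCc3ccccc3)cc2O[C@@H](c2ccc(OCc3ccccc3)cc2)[C@@H]1c1c(OCOC)cc(OCc2ccccc2)c2c(=O)cc(-c3ccc(OCc4ccccc4)cc3)oc12 | intermediate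
22 | (2R,3S)-5,7-bis(benzyloxy)-2-[4-(benzyloxy)phenyl]-3-{5-(benzyloxy)-2-[4-(benzyloxy)phenyl]-7-hydroxy-4-oxo-4H-chromen-8-yl}chroman-4-one | O=C1c2c(OCc3ccccc3)cc(OCc3ccccc3)cc2O[C@@H](c2ccc(OCc3ccccc3)cc2)[C@@H]1c1c(O)cc(OCc2ccccc2)c2c(=O)cc(-c3ccc(OCc4ccccc4)cc3)oc12 | intermediate
23 | sodium 5-(benzyloxy)-2-[4-(benzyloxy)phenyl]-8-{(2R,3S)-5,7-bis(benzyloxy)-2-[4-(benzyloxy)phenyl]-4-oxochroman-3-yl}-4-oxo-4H-chromen-7-yl sulfate | O=C1c2c(OCc3ccccc3)cc(OCc3ccccc3)cc2O[C@@H](c2ccc(OCc3ccccc3)cc2)[C@@H]1c1c(OS(=O)(=O)[O-])cc(OCc2ccccc2)c2c(=O)cc(-c3ccc(OCc4ccccc4)cc3)oc12.[Na+] | intermediate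
24 | sodium 8-[(2R,3S)-5,7-dihydroxy-2-(4-hydroxyphenyl)-4-oxochroman-3-yl]-5-hydroxy-2-(4-hydroxyphenyl)-4-oxo-4H-chromen-7-yl sulfate | O=C1c2c(O)cc(O)cc2O[C@@H](c2ccc(O)cc2)[C@@H]1c1c(OS(=O)(=O)[O-])cc(O)c2c(=O)cc(-c3ccc(O)cc3)oc12.[Na+] | intermediate (not isolated)
25 | 8-[(2R,3S)-5,7-dihydroxy-2-(4-hydroxyphenyl)-4-oxochroman-3-yl]-5-hydroxy-2-(4-hydroxyphenyl)-4-oxo-4H-chromen-7-yl hydrogen sulfate (CNP0271389.1) | O=C1c2c(O)cc(O)cc2O[C@@H](c2ccc(O)cc2)[C@@H]1c1c(OS(=O)(=O)O)cc(O)c2c(=O)cc(-c3ccc(O)cc3)oc12 | target

## Step count and least certain steps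

Total: 14 steps. Longest linear sequence: 11 steps (steps 4 to 14, from 8); steps 1 to 3 form the convergent branch to 7.

**Step 10 (key step, new method).**
- Risk: acyl transfer to the aryl anion may be too slow, because the carbonyl is deactivated by the methoxy donor and shielded by the doubly ortho-substituted aryl group. Proton return to the anion would then leave plain O-arylation, or the enol ether would degrade under hot fluoride.
- Fallback, from 12 back to 18, known chemistry: saponification of 12 with LiOH gives the arylacetic acid F1. Its fluoride-induced insertion into the aryne from 7 (CsF, THF, 125 °C) gives the ortho-hydroxyaryl benzyl ketone F2, whose carbonyl is neither conjugated nor as crowded. Heating F2 with N,N-dimethylformamide dimethyl acetal in toluene gives the enaminone F3, which cyclises with loss of dimethylamine to 18. This is the classical isoflavone annulation. C2 is then added after the acyl transfer and not before it.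

**Step 11 (new method).**
- Risk: no migratory insertion because the C3 aryl group blocks the palladium–aryl species, or poor facial selectivity, with protodeboronation and homocoupling of 19 taking over. Slowly interconverting rotamers about the C3–C8'' axis may also react at different rates.
- Fallback, from 18 back to 21, known chemistry: copper-mediated conjugate addition of 4-(benzyloxy)phenylmagnesium bromide F4 (CuBr·SMe2, TMSCl, THF, −78 → −20 °C), a known reaction of chromones, gives the silyl enol ether F5. Hydrolysis with dilute aqueous citric acid and equilibration at C3 give the racemic trans ketone, that is 21 together with its (2S,3R)-enantiomer F6. Preparative chromatography on a chiral stationary phase separates the two, and 21 rejoins the route at step 12.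

**Step 4.**
- Risk: incomplete discrimination between O7 and O4', giving over-alkylation and unreacted 8 that are hard to separate as polar phenols.
- Fallback, from 8 back to 9: peracetylation (Ac2O, pyridine) gives apigenin triacetate F7. The 7-acetate, the most electrophilic, is removed selectively with thiophenol and imidazole in N-methylpyrrolidone to give the 4',5-diacetate F8. Methoxymethylation as in step 4, with i-Pr2NEt as base, gives the 7-O-methoxymethyl diacetate F9. Methanolysis of the acetates (K2CO3, MeOH) gives 9. This costs three more steps but addresses each phenol unambiguously.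

**Step 7.**
- Risk: slow oxidative addition or transmetalation at the doubly ortho-substituted iodide, with reduction of the C–I bond.
- Fallback, from 11 back to 14: Miyaura borylation (B2pin2, KOAc, PdCl2(dppf), dioxane, 90 °C) gives the pinacol boronate F10. Suzuki–Miyaura coupling with methyl (Z)-2-iodo-3-methoxyacrylate F11 (Pd(OAc)2, SPhos, K3PO4, toluene/H2O) proceeds with retention at the alkene and gives 14 directly. This replaces steps 7 and 8 by the established cross-coupling entry to beta-methoxyacrylates.

**Step 13.**
- Risk: sluggish sulfation of the hindered phenol, and loss of the sulfate or opening of the flavanone while the polar salt is handled and purified.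
- Fallback, from 22 back to 25: 2,2,2-trichloroethyl chlorosulfate with Et3N and DMAP in THF gives the neutral sulfate diester F12, which can be purified by ordinary chromatography. Transfer hydrogenolysis (10% Pd/C, HCO2NH4, MeOH/THF, rt) removes the trichloroethyl group and the five benzyl groups in one buffered operation to give the ammonium salt F13. One equivalent of cold acid converts F13 into 25.

Further compounds
F1 | step 10 | 2-(Fv)acetic acid | OC(=O)Cc1c(OCOC)cc(OCc2ccccc2)c2c(=O)cc(-c3ccc(OCc4ccccc4)cc3)oc12
F2 | step 10 | 1-[2,4-bis(benzyloxy)-6-hydroxyphenyl]-2-(Fv)ethan-1-one | O=C(Cc1c(OCOC)cc(OCc2ccccc2)c2c(=O)cc(-c3ccc(OCc4ccccc4)cc3)oc12)c1c(O)cc(OCc2ccccc2)cc1OCc1ccccc1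
F3 | step 10 | 1-[2,4-bis(benzyloxy)-6-hydroxyphenyl]-3-(dimethylamino)-2-(Fv)prop-2-en-1-one | CN(C)C=C(C(=O)c1c(O)cc(OCc2ccccc2)cc1OCc1ccccc1)c1c(OCOC)cc(OCc2ccccc2)c2c(=O)cc(-c3ccc(OCc4ccccc4)cc3)oc12
F4 | step 11 | 4-(benzyloxy)phenylmagnesium bromide | Br[Mg]c1ccc(OCc2ccccc2)cc1
F5 | step 11 | racemic 5,7-bis(benzyloxy)-2-[4-(benzyloxy)phenyl]-3-(Fv)-4-(trimethylsilyloxy)-2H-chromene | C[Si](C)(C)OC1=C(c2c(OCOC)cc(OCc3ccccc3)c3c(=O)cc(-c4ccc(OCc5ccccc5)cc4)oc23)C(c2ccc(OCc3ccccc3)cc2)Oc2cc(OCc3ccccc3)cc(OCc3ccccc3)c12
F6 | step 11 | (2S,3R)-5,7-bis(benzyloxy)-2-[4-(benzyloxy)phenyl]-3-(Fv)chroman-4-one (enantiomer of 21, formed with 21 as the racemate) | O=C1c2c(OCc3ccccc3)cc(OCc3ccccc3)cc2O[C@H](c2ccc(OCc3ccccc3)cc2)[C@H]1c1c(OCOC)cc(OCc2ccccc2)c2c(=O)cc(-c3ccc(OCc4ccccc4)cc3)oc12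
F7 | step 4 | apigenin 4',5,7-triacetate | CC(=O)Oc1ccc(cc1)-c1cc(=O)c2c(OC(C)=O)cc(OC(C)=O)cc2o1
F8 | step 4 | apigenin 4',5-diacetate | CC(=O)Oc1ccc(cc1)-c1cc(=O)c2c(OC(C)=O)cc(O)cc2o1
F9 | step 4 | 7-O-(methoxymethyl)apigenin 4',5-diacetate | CC(=O)Oc1ccc(cc1)-c1cc(=O)c2c(OC(C)=O)cc(OCOC)cc2o1
F10 | step 7 | 5-(benzyloxy)-2-[4-(benzyloxy)phenyl]-7-(methoxymethoxy)-8-(4,4,5,5-tetramethyl-1,3,2-dioxaborolan-2-yl)-4H-chromen-4-one | CC1(C)OB(OC1(C)C)c1c(OCOC)cc(OCc2ccccc2)c2c(=O)cc(-c3ccc(OCc4ccccc4)cc3)oc12
F11 | step 7 | methyl (Z)-2-iodo-3-methoxyacrylate | CO/C=C(\I)C(=O)OC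
F12 | step 13 | 5-(benzyloxy)-2-[4-(benzyloxy)phenyl]-8-{(2R,3S)-5,7-bis(benzyloxy)-2-[4-(benzyloxy)phenyl]-4-oxochroman-3-yl}-4-oxo-4H-chromen-7-yl 2,2,2-trichloroethyl sulfate | O=C1c2c(OCc3ccccc3)cc(OCc3ccccc3)cc2O[C@@H](c2ccc(OCc3ccccc3)cc2)[C@@H]1c1c(OS(=O)(=O)OCC(Cl)(Cl)Cl)cc(OCc2ccccc2)c2c(=O)cc(-c3ccc(OCc4ccccc4)cc3)oc12
F13 | step 13 | ammonium 8-[(2R,3S)-5,7-dihydroxy-2-(4-hydroxyphenyl)-4-oxochroman-3-yl]-5-hydroxy-2-(4-hydroxyphenyl)-4-oxo-4H-chromen-7-yl sulfate | [NH4+].O=C1c2c(O)cc(O)cc2O[C@@H](c2ccc(O)cc2)[C@@H]1c1c(OS(=O)(=O)[O-])cc(O)c2c(=O)cc(-c3ccc(O)cc3)oc12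
A1 | alternative 1 | (2R,3S)-pentabenzyl flavanone–flavone with free 7''-hydroxyl (identical with 22) | O=C1c2c(OCc3ccccc3)cc(OCc3ccccc3)cc2O[C@@H](c2ccc(OCc3ccccc3)cc2)[C@@H]1c1c(O)cc(OCc2ccccc2)c2c(=O)cc(-c3ccc(OCc4ccccc4)cc3)oc12
A2 | alternative 1 | (2R,3S)-5,7-bis(benzyloxy)-2-[4-(benzyloxy)phenyl]-3-[4-(benzyloxy)-2,6-dihydroxy-3-iodophenyl]chroman-4-one | O=C1c2c(OCc3ccccc3)cc(OCc3ccccc3)cc2O[C@@H](c2ccc(OCc3ccccc3)cc2)[C@@H]1c1c(O)cc(OCc2ccccc2)c(I)c1O
A3 | alternative 1 | 4-(benzyloxy)phenylacetylene | C#Cc1ccc(OCc2ccccc2)cc1
A4 | alternative 1 | carbon monoxide | [C-]#[O+]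
A5 | alternative 2 | all-trans 4-methoxy-2,3-diarylchroman with 7''-O-(2,2,2-trichloroethyl) sulfate | CO[C@H]1c2c(OCc3ccccc3)cc(OCc3ccccc3)cc2O[C@@H](c2ccc(OCc3ccccc3)cc2)[C@@H]1c1c(OS(=O)(=O)OCC(Cl)(Cl)Cl)cc(OCc2ccccc2)c2c(=O)cc(-c3ccc(OCc4ccccc4)cc3)oc12
A6 | alternative 2 | 2,4-bis(benzyloxy)-6-hydroxybenzaldehyde | O=Cc1c(O)cc(OCc2ccccc2)cc1OCc1ccccc1
A7 | alternative 2 | trimethyl orthoformate | COC(OC)OC
A8 | alternative 2 | 5-(benzyloxy)-2-[4-(benzyloxy)phenyl]-8-[(E)-4-(benzyloxy)styryl]-4-oxo-4H-chromen-7-yl 2,2,2-trichloroethyl sulfate | O=c1cc(-c2ccc(OCc3ccccc3)cc2)oc2c(/C=C/c3ccc(OCc4ccccc4)cc3)c(OS(=O)(=O)OCC(Cl)(Cl)Cl)cc(OCc3ccccc3)c12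
A9 | alternative 3 | 3-hydroxy-3-(Fv)flavanone with the two aryl groups trans | O=C1c2c(OCc3ccccc3)cc(OCc3ccccc3)cc2O[C@@H](c2ccc(OCc3ccccc3)cc2)[C@]1(O)c1c(OCOC)cc(OCc2ccccc2)c2c(=O)cc(-c3ccc(OCc4ccccc4)cc3)oc12
A10 | alternative 3 | racemic 2,4-bis(benzyloxy)-6-{1-[4-(benzyloxy)phenyl]-2-oxo-2-(Fv)ethoxy}benzaldehyde | O=Cc1c(OCc2ccccc2)cc(OCc2ccccc2)cc1OC(c1ccc(OCc2ccccc2)cc1)C(=O)c1c(OCOC)cc(OCc2ccccc2)c2c(=O)cc(-c3ccc(OCc4ccccc4)cc3)oc12
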